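**Plan**

- Retrosynthesis: the two acyl–oxygen bonds at O1 and O4 and all benzyl groups are removed first, leading back to a symmetrical 2,5-dihydroxy-3,6-diaryl-1,4-benzoquinone. Its central ring is then cut at C2–C3, C4–C5 and C5–C6.
- Enabling feature: in the central benzene ring (C1 3-hydroxybutanoyloxy, C2 OH, C3 aryl, C4 3-phenylpropanoyloxy, C5 OH, C6 aryl) the para oxygens on C2 and C5 each lie between an aryl carbon and an oxygen-bearing carbon. C2 is therefore a carbene carbon and C5 a carbonyl ligand of a chromium carbene benzannulation, with C1=C6 from an α-alkoxy-β-aryl alkenyl group and C3≡C4 from an aryl ynol ether.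
- Forward: the alkenyl carbene complex comes from 4-(benzyloxy)benzaldehyde via the α-ethoxycinnamoyl chloride, and the ynol ether from ethoxyacetylene by Negishi coupling. The benzannulation builds the central ring, the only ring formed in the route.
- End game: oxidation to the quinone, hydrolysis of the two vinylogous esters, acylation of the two enol oxygens in turn, then one hydrogenation that reduces the quinone and removes three benzyl ethers.
- Stereochemistry: the single (S) centre is bought with methyl (S)-3-hydroxybutanoate and its C–O bond is never broken.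

Key step: step 5

Remark on the chemistry: the two aryl groups are identical, so the diaryl core has a twofold axis exchanging C1 with C4 and C2 with C5. It therefore does not matter which enol oxygen of the dihydroxyquinone receives which acyl group; only mono- versus bis-acylation has to be controlled.

**Route**

Step 1
Reactants: 1 4-(benzyloxy)benzaldehyde; 2 ethyl ethoxyacetate
Product: 4 (Z)-3-[4-(benzyloxy)phenyl]-2-ethoxyprop-2-enoic acid, via ethyl (Z)-α-ethoxycinnamate 3 (not isolated)
Conditions: NaOEt, EtOH, 0 °C to reflux; then aq. NaOH, reflux; then aq. HCl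
Reagents that add atoms: sodium hydroxide, [Na+].[OH-]
Why: A Claisen-type aldol condensation of the ester enolate with the non-enolisable aldehyde, followed by E1cB dehydration, should give the thermodynamically preferred (Z)-α-ethoxycinnamate (aryl trans to the carboxyl group), which is saponified in the same pot.

Step 2
Reactants: 4 (Z)-3-[4-(benzyloxy)phenyl]-2-ethoxyprop-2-enoic acid
Product: 5 (Z)-3-[4-(benzyloxy)phenyl]-2-ethoxyprop-2-enoyl chloride
Conditions: (COCl)2, cat. DMF, CH2Cl2, 0 °C to rt; used crude
Reagents that add atoms: oxalyl chloride, ClC(=O)C(=O)Cl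
Why: Vilsmeier-catalysed acid chloride formation is routine for α-alkoxyacrylic acids and should leave the captodative enol ether and the benzyl ether untouched.

Step 3
Reactants: 5 (Z)-3-[4-(benzyloxy)phenyl]-2-ethoxyprop-2-enoyl chloride; 6 chromium hexacarbonyl, Cr(CO)6
Product: 9 pentacarbonyl[(Z)-3-(4-benzyloxyphenyl)-2-ethoxy-1-methoxyprop-2-en-1-ylidene]chromium, via disodium pentacarbonylchromate 7 (not isolated), via sodium acylchromate 8 (not isolated)
Conditions: Cr(CO)6, sodium naphthalenide NaC10H8 (2 equiv), THF, −78 °C; then 5, −78 to 0 °C; then Me3OBF4, CH2Cl2, 0 °C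
Reagents that add atoms: trimethyloxonium tetrafluoroborate, C[O+](C)C.F[B-](F)(F)F
Why: Reductive formation of the pentacarbonylchromate dianion, its acylation by an acid chloride and O-methylation of the acylchromate with a Meerwein salt is the chromate-dianion route to Fischer alkoxycarbene complexes, chosen because the matching α-ethoxy-β-arylvinyllithium is not reliably available by deprotonation.

Step 4
Reactants: 10 1-(benzyloxy)-4-iodobenzene; 11 ethoxyacetylene
Product: 14 1-(benzyloxy)-4-(ethoxyethynyl)benzene, via lithium ethoxyacetylide 12 (not isolated), via (ethoxyethynyl)zinc chloride 13 (not isolated)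
Conditions: n-BuLi, THF, −78 °C; ZnCl2, −78 to 0 °C; then 10, Pd(PPh3)4 (5 mol %), THF, rt; chromatography on Et3N-deactivated silica
Reagents that add atoms: none
Why: Negishi coupling of an alkoxyethynylzinc chloride with an aryl iodide under zerovalent palladium catalysis is the established entry to 1-alkoxy-2-arylacetylenes and avoids the amine and copper salts to which ynol ethers are sensitive.

Step 5
Reactants: 9 pentacarbonyl[(Z)-3-(4-benzyloxyphenyl)-2-ethoxy-1-methoxyprop-2-en-1-ylidene]chromium; 14 1-(benzyloxy)-4-(ethoxyethynyl)benzene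
Product: 16 2,5-bis[4-(benzyloxy)phenyl]-3,6-diethoxy-4-methoxyphenol (target numbering: C1 OEt, C2 OMe, C3 aryl, C4 OEt, C5 OH, C6 aryl), via tricarbonylchromium arene complex 15 (not isolated)
Conditions: 9 (1 equiv), 14 (1.5 equiv), THF (0.05 M), 50 °C, Ar; then CO (1 atm), hν (Pyrex-filtered Hg lamp), rt; then air, rt
Reagents that add atoms: none
Why: Proposed new method: heating expels one carbonyl ligand from 9, ynol ether 14 binds and inserts into the chromium–carbon double bond with its nucleophilic aryl-bearing carbon attacking the electrophilic carbene carbon (C2–C3), carbonyl insertion at the new ethoxy-substituted carbene carbon (C4–C5) gives a chromium-bound dienylketene, and 6π-electrocyclisation onto the β-carbon of the former alkenyl group (C5–C6) followed by enolisation gives the chromium-bound phenol 15, from which air releases 16. The closest known reaction is the Dötz benzannulation of alkenyl and α-alkoxyalkenyl methoxycarbene complexes of chromium with alkynes; the new element is the aryl ynol ether as alkyne, whose insertion has its nearest analogy in the insertion of ynamines into Fischer carbene complexes, which gives the heteroatom-stabilised carbene of the same orientation. Because the ethoxy-stabilised vinylcarbene may be slow to insert a carbonyl ligand, the thermal stage is followed by irradiation under CO, conditions known to turn dienyl(alkoxy)carbene chromium complexes into o-alkoxyphenols through the same ketene. The central benzene ring is closed by 6π-electrocyclisation of the dienylketene (a formal [3+2+1] assembly), and no stereocentre is formed. The step needs the orientation aryl carbon to carbene carbon and ethoxy carbon to carbonyl carbon, which the polarisation of the ynol ether and oxygen stabilisation of the new carbene carbon should secure, and the hydrogen on C6 of 9 allows the final aromatisation.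

Step 6
Reactants: 16 2,5-bis[4-(benzyloxy)phenyl]-3,6-diethoxy-4-methoxyphenol
Product: 17 2,5-bis[4-(benzyloxy)phenyl]-3,6-diethoxycyclohexa-2,5-diene-1,4-dione
Conditions: (NH4)2Ce(NO3)6 (2.2 equiv), MeCN–H2O, 0 °C
Reagents that add atoms: water, O
Why: Oxidative demethylation of a p-methoxyphenol by tetravalent cerium (two one-electron oxidations, water attack at C2, loss of methanol) should be much faster than attack on the benzyloxyphenyl rings and gives the C2-symmetric quinone.

Step 7
Reactants: 17 2,5-bis[4-(benzyloxy)phenyl]-3,6-diethoxycyclohexa-2,5-diene-1,4-dione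
Product: 18 2,5-bis[4-(benzyloxy)phenyl]-3,6-dihydroxycyclohexa-2,5-diene-1,4-dione
Conditions: aq. NaOH (2 M), dioxane–EtOH, 70 °C; then aq. HCl
Reagents that add atoms: sodium hydroxide, [Na+].[OH-]
Why: Both ethoxy groups are vinylogous esters, so hydroxide should displace them by addition–elimination at C1 and C4, the classical hydrolysis of 2,5-dialkoxy-3,6-diarylbenzoquinones to the vinylogous diacid.

Step 8
Reactants: 19 methyl (S)-3-hydroxybutanoate
Product: 20 methyl (S)-3-(benzyloxy)butanoate
Conditions: benzyl 2,2,2-trichloroacetimidate, cat. TfOH, CH2Cl2–cyclohexane, 0 °C to rt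
Reagents that add atoms: benzyl 2,2,2-trichloroacetimidate, N=C(OCc1ccccc1)C(Cl)(Cl)Cl
Why: Acid-catalysed trichloroacetimidate benzylation etherifies the β-hydroxy ester without base, so β-elimination is avoided and the stereocentre, whose C–O bond is not broken, keeps its (S) configuration.

Step 9
Reactants: 20 methyl (S)-3-(benzyloxy)butanoate
Product: 21 (S)-3-(benzyloxy)butanoic acid
Conditions: LiOH, THF–H2O, 0 °C to rt; then aq. HCl
Reagents that add atoms: lithium hydroxide, [Li+].[OH-]
Why: Mild saponification cleaves the methyl ester while the β-benzyloxy group and the stereocentre should be unaffected at low temperature.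

Step 10
Reactants: 21 (S)-3-(benzyloxy)butanoic acid
Product: 22 (S)-3-(benzyloxy)butanoyl chloride
Conditions: (COCl)2, cat. DMF, CH2Cl2, 0 °C to rt; used crude
Reagents that add atoms: oxalyl chloride, ClC(=O)C(=O)Cl
Why: Standard Vilsmeier-catalysed acid chloride formation under neutral conditions does not touch the remote stereocentre or the benzyl ether.

Step 11
Reactants: 18 2,5-bis[4-(benzyloxy)phenyl]-3,6-dihydroxycyclohexa-2,5-diene-1,4-dione; 23 3-phenylpropanoyl chloride
Product: 24 2,5-bis[4-(benzyloxy)phenyl]-4-hydroxy-3,6-dioxocyclohexa-1,4-dien-1-yl 3-phenylpropanoate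
Conditions: 2,6-lutidine (1.0 equiv), 23 (0.9 equiv, slow addition), CH2Cl2, −40 to 0 °C; recovered 18 recycled
Reagents that add atoms: none
Why: O-acylation of the enolate of a vinylogous acid by an acid chloride is a routine esterification, and since the two enol hydroxyls of 18 are symmetry-equivalent only the degree of acylation needs control, which substoichiometric acid chloride, one equivalent of a hindered base and recycling of 18 should provide.

Step 12
Reactants: 24 2,5-bis[4-(benzyloxy)phenyl]-4-hydroxy-3,6-dioxocyclohexa-1,4-dien-1-yl 3-phenylpropanoate; 22 (S)-3-(benzyloxy)butanoyl chloride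
Product: 25 2,5-bis[4-(benzyloxy)phenyl]-3,6-dioxo-4-(3-phenylpropanoyloxy)cyclohexa-1,4-dien-1-yl (S)-3-(benzyloxy)butanoate
Conditions: 2,6-lutidine (1.5 equiv), 22 (1.3 equiv), CH2Cl2, −20 to 0 °C
Reagents that add atoms: none
Why: The remaining enol hydroxyl is esterified in the same way, and the hindered, weak, non-nucleophilic base should avoid both acyl transfer from the existing vinylogous anhydride and ketene formation or β-elimination from 22, leaving the stereocentre untouched.

Step 13
Reactants: 25 2,5-bis[4-(benzyloxy)phenyl]-3,6-dioxo-4-(3-phenylpropanoyloxy)cyclohexa-1,4-dien-1-yl (S)-3-(benzyloxy)butanoate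
Product: 26 2,5-dihydroxy-3,6-bis(4-hydroxyphenyl)-4-(3-phenylpropanoyloxy)phenyl (S)-3-hydroxybutanoate (CNP0296884.1)
Conditions: H2 (1 atm), Pd(OH)2/C, EtOAc–THF, rt; filtration and concentration under Ar with degassed solvents
Reagents that add atoms: none
Why: Catalytic hydrogenation should reduce the quinone to the hydroquinone (freeing the C2 and C5 hydroxyls) and hydrogenolyse the two aryl benzyl ethers and the alkyl benzyl ether in one neutral, non-nucleophilic operation that leaves both aryl esters in place and the (S) centre unchanged.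

**Compound list**

1 | 4-(benzyloxy)benzaldehyde | O=Cc1ccc(OCc2ccccc2)cc1 | starting material
2 | ethyl ethoxyacetate | CCOCC(=O)OCC | starting material
3 | ethyl (Z)-3-[4-(benzyloxy)phenyl]-2-ethoxyprop-2-enoate | CCO/C(=C\c1ccc(OCc2ccccc2)cc1)C(=O)OCC | intermediate (not isolated)
4 | (Z)-3-[4-(benzyloxy)phenyl]-2-ethoxyprop-2-enoic acid | CCO/C(=C\c1ccc(OCc2ccccc2)cc1)C(=O)O | intermediate
5 | (Z)-3-[4-(benzyloxy)phenyl]-2-ethoxyprop-2-enoyl chloride | CCO/C(=C\c1ccc(OCc2ccccc2)cc1)C(=O)Cl | intermediate
6 | chromium hexacarbonyl, Cr(CO)6 | O=C=[Cr](=C=O)(=C=O)(=C=O)(=C=O)=C=O | starting material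
7 | disodium pentacarbonylchromate, Na2[Cr(CO)5] | [Na+].[Na+].O=C=[Cr-2](=C=O)(=C=O)(=C=O)=C=O | intermediate (not isolated)
8 | sodium pentacarbonyl[(Z)-3-(4-benzyloxyphenyl)-2-ethoxyprop-2-enoyl]chromate | [Na+].CCO/C(=C\c1ccc(OCc2ccccc2)cc1)C(=O)[Cr-](=C=O)(=C=O)(=C=O)(=C=O)=C=O | intermediate (not isolated)
9 | pentacarbonyl[(Z)-3-(4-benzyloxyphenyl)-2-ethoxy-1-methoxyprop-2-en-1-ylidene]chromium | COC(=[Cr](=C=O)(=C=O)(=C=O)(=C=O)=C=O)/C(OCC)=C/c1ccc(OCc2ccccc2)cc1 | intermediate (key-step precursor)
10 | 1-(benzyloxy)-4-iodobenzene | Ic1ccc(OCc2ccccc2)cc1 | starting material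
11 | ethoxyacetylene | C#COCC | starting material
12 | lithium ethoxyacetylide | [Li]C#COCC | intermediate (not isolated)
13 | (ethoxyethynyl)zinc chloride | Cl[Zn]C#COCC | intermediate (not isolated)
14 | 1-(benzyloxy)-4-(ethoxyethynyl)benzene | CCOC#Cc1ccc(OCc2ccccc2)cc1 | intermediate (key-step precursor)
15 | tricarbonyl(η6-arene)chromium complex of phenol 16 (chromium on the new central ring) | COc1c(OCC)c(-c2ccc(OCc3ccccc3)cc2)c(O)c(OCC)c1-c1ccc(OCc2ccccc2)cc1.O=C=[Cr](=C=O)=C=O | intermediate (not isolated)
16 | 2,5-bis[4-(benzyloxy)phenyl]-3,6-diethoxy-4-methoxyphenol | COc1c(OCC)c(-c2ccc(OCc3ccccc3)cc2)c(O)c(OCC)c1-c1ccc(OCc2ccccc2)cc1 | intermediate (key-step product)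
17 | 2,5-bis[4-(benzyloxy)phenyl]-3,6-diethoxycyclohexa-2,5-diene-1,4-dione | CCOC1=C(c2ccc(OCc3ccccc3)cc2)C(=O)C(OCC)=C(c2ccc(OCc3ccccc3)cc2)C1=O | intermediate
18 | 2,5-bis[4-(benzyloxy)phenyl]-3,6-dihydroxycyclohexa-2,5-diene-1,4-dione | OC1=C(c2ccc(OCc3ccccc3)cc2)C(=O)C(O)=C(c2ccc(OCc3ccccc3)cc2)C1=O | intermediate
19 | methyl (S)-3-hydroxybutanoate | C[C@H](O)CC(=O)OC | starting material
20 | methyl (S)-3-(benzyloxy)butanoate | C[C@H](OCc1ccccc1)CC(=O)OC | intermediate
21 | (S)-3-(benzyloxy)butanoic acid | C[C@H](OCc1ccccc1)CC(=O)O | intermediate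
22 | (S)-3-(benzyloxy)butanoyl chloride | C[C@H](OCc1ccccc1)CC(=O)Cl | intermediate
23 | 3-phenylpropanoyl chloride | O=C(Cl)CCc1ccccc1 | starting material
24 | 2,5-bis[4-(benzyloxy)phenyl]-4-hydroxy-3,6-dioxocyclohexa-1,4-dien-1-yl 3-phenylpropanoate | O=C(CCc1ccccc1)OC1=C(c2ccc(OCc3ccccc3)cc2)C(=O)C(O)=C(c2ccc(OCc3ccccc3)cc2)C1=O | intermediate
25 | 2,5-bis[4-(benzyloxy)phenyl]-3,6-dioxo-4-(3-phenylpropanoyloxy)cyclohexa-1,4-dien-1-yl (S)-3-(benzyloxy)butanoate | C[C@H](OCc1ccccc1)CC(=O)OC1=C(c2ccc(OCc3ccccc3)cc2)C(=O)C(OC(=O)CCc2ccccc2)=C(c2ccc(OCc3ccccc3)cc2)C1=O | intermediate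
26 | 2,5-dihydroxy-3,6-bis(4-hydroxyphenyl)-4-(3-phenylpropanoyloxy)phenyl (S)-3-hydroxybutanoate (CNP0296884.1) | C[C@H](O)CC(=O)Oc1c(O)c(-c2ccc(O)cc2)c(OC(=O)CCc2ccccc2)c(O)c1-c1ccc(O)cc1 | target

**Summary**

Total step count: 13.
Longest linear sequence: 9 steps (steps 1, 2, 3, 5, 6, 7, 11, 12, 13).

**Steps most likely to fail**

1. Step 5 (proposed new method). The sequence may stop after alkyne insertion at the ethoxy-stabilised carbene, so that no carbonyl ligand is inserted and no ring closes. The ynol ether may also be consumed by oligomerisation or by addition of the phenolic product.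
Fallback (known chemistry, no benzannulation): setting out from iodide 10, Miyaura borylation (B2pin2, Pd(dppf)Cl2, KOAc, dioxane, 80 °C) gives 2-[4-(benzyloxy)phenyl]-4,4,5,5-tetramethyl-1,3,2-dioxaborolane F1. Its coupling partner, 2,5-dibromo-3,6-dimethoxy-1,4-benzoquinone F2, is made from commercial bromanil with NaOMe in MeOH. Twofold Suzuki coupling of F1 with F2 (Pd(PPh3)4, K2CO3, dioxane–H2O, 80 °C) forms the C3–aryl and C6–aryl bonds on the preformed quinone and gives 2,5-bis[4-(benzyloxy)phenyl]-3,6-dimethoxycyclohexa-2,5-diene-1,4-dione F3. Hydrolysis with aqueous NaOH as in step 7 comes back to the route at 18.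

2. Step 3. The strongly reducing chromate dianion may transfer an electron to, or add in conjugate fashion to, the unsaturated acid chloride instead of substituting at the acyl carbon, and O-methylation of the acylchromate may be incomplete.
Fallback (organolithium route instead of chromate acylation): setting out from ynol ether 14, syn-hydrostannation with Bu3SnH and catalytic Pd(PPh3)4 in THF should place tin on the oxygen-bearing carbon and give (E)-tributyl{2-[4-(benzyloxy)phenyl]-1-ethoxyethenyl}stannane F4. Tin–lithium exchange with n-BuLi (THF, −78 °C) gives (Z)-{2-[4-(benzyloxy)phenyl]-1-ethoxyethenyl}lithium F5. F5 adds to Cr(CO)6 (6) to give lithium pentacarbonyl[(Z)-3-(4-benzyloxyphenyl)-2-ethoxyprop-2-enoyl]chromate F6, and O-methylation with Me3OBF4 comes back to the route at 9.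

3. Step 11. Acylation of the second enol oxygen may compete with acylation of the first, so that the symmetric diol is converted to a near-statistical mixture of unreacted diol, mono-ester and bis-ester.
Fallback (selective removal instead of selective introduction of one acyl group): setting out from 18, exhaustive acylation with excess 23 and 2,6-lutidine gives 2,5-bis[4-(benzyloxy)phenyl]-3,6-dioxocyclohexa-1,4-diene-1,4-diyl bis(3-phenylpropanoate) F7. One equivalent of NaOMe in THF–MeOH at −40 °C should then remove a single acyl group, because the enolate formed by the first cleavage makes the second ester a much poorer acylating agent. Acidification comes back to the route at 24.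

**Further compounds**

F1 | step 5 | 2-[4-(benzyloxy)phenyl]-4,4,5,5-tetramethyl-1,3,2-dioxaborolane | CC1(C)OB(c2ccc(OCc3ccccc3)cc2)OC1(C)C
F2 | step 5 | 2,5-dibromo-3,6-dimethoxycyclohexa-2,5-diene-1,4-dione | COC1=C(Br)C(=O)C(OC)=C(Br)C1=O
F3 | step 5 | 2,5-bis[4-(benzyloxy)phenyl]-3,6-dimethoxycyclohexa-2,5-diene-1,4-dione | COC1=C(c2ccc(OCc3ccccc3)cc2)C(=O)C(OC)=C(c2ccc(OCc3ccccc3)cc2)C1=O
F4 | step 3 | (E)-tributyl{2-[4-(benzyloxy)phenyl]-1-ethoxyethenyl}stannane | CCCC[Sn](CCCC)(CCCC)/C(OCC)=C/c1ccc(OCc2ccccc2)cc1
F5 | step 3 | (Z)-{2-[4-(benzyloxy)phenyl]-1-ethoxyethenyl}lithium | [Li]/C(OCC)=C/c1ccc(OCc2ccccc2)cc1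
F6 | step 3 | lithium pentacarbonyl[(Z)-3-(4-benzyloxyphenyl)-2-ethoxyprop-2-enoyl]chromate | [Li+].CCO/C(=C\c1ccc(OCc2ccccc2)cc1)C(=O)[Cr-](=C=O)(=C=O)(=C=O)(=C=O)=C=O
F7 | step 11 | 2,5-bis[4-(benzyloxy)phenyl]-3,6-dioxocyclohexa-1,4-diene-1,4-diyl bis(3-phenylpropanoate) | O=C(CCc1ccccc1)OC1=C(c2ccc(OCc3ccccc3)cc2)C(=O)C(OC(=O)CCc2ccccc2)=C(c2ccc(OCc3ccccc3)cc2)C1=O
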